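**Plan**

- Retrosynthesis: the C4 ketone is masked as a 4-ethoxy enol ether. Ring C is then cut at C2–C3 and C4–C4a, which removes C3/C4 as ethoxyacetylene and leaves an α-acetoxy aryl ether. That ether is traced back to the aryl ester of 2,3,4,5-tetramethoxyphenol and 4-methoxybenzoyl chloride.
- Enabling feature: C2 lies between O1 and the 4-methoxyphenyl ring B, so it can exist as a stabilised O-aryl oxocarbenium ion. C4a is the only unsubstituted carbon of ring A, ortho to O1 and to the C5 methoxy group and para to the C7 methoxy group.
- Forward order: rings A and B come from the starting materials (phenol from 1,2,3,4-tetramethoxybenzene, then esterification and reductive acetylation). Ring C is the only ring made, closed in one operation (C2–C3 first, C4–C4a second), and the enol ether is then hydrolysed.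
- Stereochemistry: C2 is the only stereocentre. It is set in the annulation by a chiral counteranion paired with the oxocarbenium ion, and no later step touches it.

Key step: step 4

Assumption: the sense of induction of the chiral anion on this acyclic O-aryl oxocarbenium ion cannot be predicted with certainty; the route is written for the enantiomer of the acid leading to (2S), which a first experiment would identify.

Step 1
Reactants: 1 1,2,3,4-tetramethoxybenzene
Product: 4 2,3,4,5-tetramethoxyphenol, via (2,3,4,5-tetramethoxyphenyl)lithium 2 (not isolated), via lithium aryltrimethoxyborate 3 (not isolated)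
Conditions: n-BuLi, TMEDA, THF, 0 °C; B(OMe)3, −78 °C → rt; then AcOH, 30% aq. H2O2, 0 °C → rt
Reagents that add atoms: hydrogen peroxide, OO
Why: Directed ortho-metalation next to a methoxy group (the two ring C–H positions are equivalent), borylation of the aryllithium and peroxide-induced aryl migration from boron to oxygen should place the hydroxyl group at the former C–H carbon.

Step 2
Reactants: 4 2,3,4,5-tetramethoxyphenol; 5 4-methoxybenzoyl chloride
Product: 6 2,3,4,5-tetramethoxyphenyl 4-methoxybenzoate
Conditions: Et3N, DMAP (cat.), CH2Cl2, 0 °C → rt
Reagents that add atoms: none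
Why: DMAP-catalysed nucleophilic acyl substitution at the acid chloride by the only nucleophilic site, the phenol oxygen, should give the aryl ester cleanly.

Step 3
Reactants: 6 2,3,4,5-tetramethoxyphenyl 4-methoxybenzoate
Product: 8 rac-(4-methoxyphenyl)(2,3,4,5-tetramethoxyphenoxy)methyl acetate, via diisobutylaluminium hemiacetal 7 (not isolated)
Conditions: i-Bu2AlH (DIBAL-H), CH2Cl2, −78 °C; then pyridine, DMAP, Ac2O, −78 → 0 °C
Reagents that add atoms: acetic anhydride, CC(=O)OC(C)=O
Why: Rychnovsky reductive acetylation: single hydride addition at −78 °C gives a tetrahedral aluminium hemiacetal that should persist at this temperature and is acetylated in situ; the acetal carbon forms as a racemate, which does not matter because it becomes planar in step 4.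

Step 4
Reactants: 8 rac-(4-methoxyphenyl)(2,3,4,5-tetramethoxyphenoxy)methyl acetate; 9 ethoxyacetylene
Product: 12 (2S)-4-ethoxy-5,6,7,8-tetramethoxy-2-(4-methoxyphenyl)-2H-chromene, via O-aryl oxocarbenium ion 10 (not isolated), via O-ethyl ketenium ion 11 (not isolated)
Conditions: the appropriate enantiomer of the IDPi Brønsted acid (BINOL-derived imidodiphosphorimidate, 3,3'-Ar = 3,5-(CF3)2C6H3, N-SO2CF3; 5 mol %), 9 (3 equiv), 5 Å MS, toluene, −78 °C; Et3N quench
Reagents that add atoms: none
Why: Proposed new method: the chiral acid protonates the acetate of 8, acetic acid leaves and the 4-methoxyphenyl-stabilised oxocarbenium ion 10 remains paired with the chiral imidodiphosphorimidate anion; the terminal carbon of ethoxyacetylene attacks C2 (C2–C3) to give the ketenium ion 11, whose digonal C4 is captured by C4a of the aryloxy ring (C4–C4a), and loss of the C4a proton restores ring A and returns the acid. The closest known reactions are the oxa-Povarov [4+2] annulation of O-aryl oxocarbenium ions with alkenes, Povarov annulations of N-aryl iminium ions with alkynes, and additions of nucleophiles to oxocarbenium ions generated from α-acetoxy ethers under ion-pairing catalysis by confined chiral acids. Ring C closes as a six-membered ring by an intramolecular Friedel–Crafts attack that is endo with respect to the former alkyne, so C3 and C4 both become ring atoms and the enol ether double bond lies inside the ring. The C2 stereocentre is set in the C2–C3 bond formation, where the confined anion should shield one face of 10 so that the alkyne adds to the face leading to (2S); the subsequent ring closure does not involve C2. Regiochemistry of the closure needs no control because C4a is the only unsubstituted carbon of the aryloxy ring and is activated by the ortho ether oxygen and the ortho and para methoxy groups, while the ethoxy group polarises the alkyne so that only its terminal carbon is nucleophilic and the cation develops at the future C4; fast intramolecular capture by this ring should outrun capture of 11 by acetic acid.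

Step 5
Reactants: 12 (2S)-4-ethoxy-5,6,7,8-tetramethoxy-2-(4-methoxyphenyl)-2H-chromene
Product: 13 (2S)-5,6,7,8-tetramethoxy-2-(4-methoxyphenyl)chroman-4-one
Conditions: 1 M aq. HCl, THF, 0 °C, 15 min
Reagents that add atoms: water, O
Why: Acid-catalysed enol ether hydrolysis of an aryl-conjugated enol ether should be fast under conditions too mild to open the pyranone ring, so the C4 ketone is revealed and C2 keeps its configuration.

**Compound list**

1 | 1,2,3,4-tetramethoxybenzene | COc1ccc(OC)c(OC)c1OC | starting material
2 | (2,3,4,5-tetramethoxyphenyl)lithium | [Li]c1cc(OC)c(OC)c(OC)c1OC | intermediate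
3 | lithium trimethoxy(2,3,4,5-tetramethoxyphenyl)borate | [Li+].CO[B-](OC)(OC)c1cc(OC)c(OC)c(OC)c1OC | intermediate
4 | 2,3,4,5-tetramethoxyphenol | COc1cc(O)c(OC)c(OC)c1OC | intermediate
5 | 4-methoxybenzoyl chloride | COc1ccc(C(Cl)=O)cc1 | starting material
6 | 2,3,4,5-tetramethoxyphenyl 4-methoxybenzoate | COc1ccc(C(=O)Oc2cc(OC)c(OC)c(OC)c2OC)cc1 | intermediate
7 | rac-[(4-methoxyphenyl)(2,3,4,5-tetramethoxyphenoxy)methoxy]bis(2-methylpropyl)aluminium (aluminium hemiacetal) | COc1ccc(C(O[Al](CC(C)C)CC(C)C)Oc2cc(OC)c(OC)c(OC)c2OC)cc1 | intermediate
8 | rac-(4-methoxyphenyl)(2,3,4,5-tetramethoxyphenoxy)methyl acetate | COc1ccc(C(OC(C)=O)Oc2cc(OC)c(OC)c(OC)c2OC)cc1 | intermediate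
9 | ethoxyacetylene (ethoxyethyne) | C#COCC | starting material
10 | (4-methoxybenzylidene)(2,3,4,5-tetramethoxyphenyl)oxonium ion, paired with the chiral anion | COc1ccc(C=[O+]c2cc(OC)c(OC)c(OC)c2OC)cc1 | intermediate
11 | (S)-O-ethyl ketenium ion (1-ethoxyvinyl cation) carrying the (4-methoxyphenyl)(2,3,4,5-tetramethoxyphenoxy)methyl group | COc1ccc([C@H](C=C=[O+]CC)Oc2cc(OC)c(OC)c(OC)c2OC)cc1 | intermediate
12 | (2S)-4-ethoxy-5,6,7,8-tetramethoxy-2-(4-methoxyphenyl)-2H-chromene | COc1ccc([C@@H]2C=C(OCC)c3c(OC)c(OC)c(OC)c(OC)c3O2)cc1 | intermediate
13 | (2S)-5,6,7,8-tetramethoxy-2-(4-methoxyphenyl)chroman-4-one, (2S)-5,6,7,8,4'-pentamethoxyflavanone | COc1ccc([C@@H]2CC(=O)c3c(OC)c(OC)c(OC)c(OC)c3O2)cc1 | target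

**Step count**

Total steps: 5. Longest linear sequence: 5 steps (1 → 4 → 6 → 8 → 12 → 13).

**Steps most likely to fail**

Step 4 (proposed new method). Several processes can go wrong:
- poor facial discrimination in the alkyne addition;
- acid-triggered consumption of ethoxyacetylene (protonation, then addition of the acetic acid that is released);
- intermolecular Friedel–Crafts alkylation of a second aryloxy ring by the oxocarbenium ion;
- erosion of enantiopurity by reversible ionisation of the C2–O1 bond of the product.

The fallback uses known chemistry, sets out from 8 and returns at 13. Ion 10 is generated under silylium ion-pair catalysis by the same class of chiral acid in the presence of 1,1-bis(trimethylsilyloxy)ethene. This is an enantioselective Mukaiyama-type addition of a silyl ketene acetal to an oxocarbenium ion from an α-acetoxy ether. It should give trimethylsilyl (3S)-3-(4-methoxyphenyl)-3-(2,3,4,5-tetramethoxyphenoxy)propanoate F1, which is hydrolysed on aqueous work-up to (3S)-3-(4-methoxyphenyl)-3-(2,3,4,5-tetramethoxyphenoxy)propanoic acid F2. Intramolecular Friedel–Crafts acylation of F2 at the single free ring carbon (trifluoroacetic anhydride, CH2Cl2, 0 °C) then closes ring C directly to 13. The two bonds are thus made in separate, precedented steps and 12 is bypassed.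

Step 3. The aluminium hemiacetal may collapse with loss of the aryloxide before it is acetylated, which leads to over-reduction, and the labile acetoxy ether may ionise during purification. The fallback sets out from 4 and returns at 8. 4-Methoxybenzaldehyde and acetyl chloride (cat. ZnCl2, CH2Cl2, 0 °C) should combine to chloro(4-methoxyphenyl)methyl acetate F3. O-Alkylation of phenol 4 with F3 (i-Pr2NEt, CH2Cl2, −20 °C) then gives 8 without the ester 6 and without any hydride reduction.

Step 1. Lithiation may be incomplete or occur twice, and the very electron-rich phenol may be over-oxidised to quinones during the peroxide treatment. The fallback sets out from 1 and returns at 4. Rieche formylation (Cl2CHOMe, TiCl4, CH2Cl2, 0 °C) should give 2,3,4,5-tetramethoxybenzaldehyde F4. Baeyer–Villiger oxidation (mCPBA, CH2Cl2) converts it to 2,3,4,5-tetramethoxyphenyl formate F5, and methanolysis (K2CO3, MeOH) releases 4 only after the oxidant has been removed.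

**Further compounds**

F1 | step 4 | trimethylsilyl (3S)-3-(4-methoxyphenyl)-3-(2,3,4,5-tetramethoxyphenoxy)propanoate | COc1ccc([C@H](CC(=O)O[Si](C)(C)C)Oc2cc(OC)c(OC)c(OC)c2OC)cc1
F2 | step 4 | (3S)-3-(4-methoxyphenyl)-3-(2,3,4,5-tetramethoxyphenoxy)propanoic acid | COc1ccc([C@H](CC(=O)O)Oc2cc(OC)c(OC)c(OC)c2OC)cc1
F3 | step 3 | chloro(4-methoxyphenyl)methyl acetate | COc1ccc(C(Cl)OC(C)=O)cc1
F4 | step 1 | 2,3,4,5-tetramethoxybenzaldehyde | COc1cc(C=O)c(OC)c(OC)c1OC
F5 | step 1 | 2,3,4,5-tetramethoxyphenyl formate | COc1cc(OC=O)c(OC)c(OC)c1OC
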